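**Retrosynthetic overview**

1. The furan-2(5H)-one ring (O1, C2 carbonyl, C3, C4 bearing CH2OH, C5 stereocentre) is made last: an O-acylation/intramolecular Wittig domino of the open-chain α-ketol 21 with Ph3P=C=C=O forms O1–C2 and closes the ring at C3=C4.
2. Enabling feature: ring C5 (bears O1), ring C4 and the hydroxymethyl carbon on C4 form a dihydroxyacetone unit, so C4 is a latent ketone next to the C5 carbinol, which is the α-ketol that a two-carbon acyl ylide closes onto.
3. 21 comes from the RAMP hydrazone of 2,2-dimethyl-1,3-dioxan-5-one and allylic bromide 13; the temporary dioxane ring and the auxiliary set the only new stereocentre and are then hydrolysed.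
4. 13 comes from (Z)-iodo alcohol 9, made by anti-carbomagnesiation/iodination of propargyl alcohol with the alkylmagnesium bromide 6 derived from (+)-sclareolide; this fixes the trisubstituted alkene.
5. Ring order: decalin rings A and B are bought with sclareolide (its lactone ring is opened in step 1); the dioxanone ring enters in step 8 and is cleaved in step 11; the furanone ring is formed last, in step 13.

Key step: step 13

Remark 1: Bic = (4aS,8aS)-2,5,5,8a-tetramethyl-3,4,4a,5,6,7,8,8a-octahydronaphthalen-1-yl (rings A and B of the target; ring B holds the tetrasubstituted alkene).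

Remark 2 (assumption): the RAMP azaenolate of the dioxanone is taken to react with the same facial sense as other RAMP ketone azaenolates, which corresponds to (R) at the new centre. If the sense were opposite, the enantiomeric auxiliary SAMP would be used with no other change.

**Route**

Step 1
Reactants: 1 (+)-sclareolide
Product: 2 methyl 2-(Bic)acetate
Conditions: conc. H2SO4, MeOH, 65 °C; chromatography on AgNO3-doped silica
Reagents that add atoms: methanol, CO
Why: Acid-catalysed cleavage of the tertiary lactone C–O bond (E1) with Fischer esterification; reversible protonation should collect the alkene isomers in the tetrasubstituted ring B alkene, the most substituted isomer, while both ring-fusion stereocentres stay untouched.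

Step 2
Reactants: 2 methyl 2-(Bic)acetate
Product: 3 2-(Bic)ethanol
Conditions: LiAlH4, Et2O, 0 °C → rt; then H2O, aq. NaOH
Reagents that add atoms: none
Why: LiAlH4 reduction of the unconjugated ester to the primary alcohol; the tetrasubstituted alkene is inert to hydride.

Step 3
Reactants: 3 2-(Bic)ethanol
Product: 4 1-bromo-2-(Bic)ethane
Conditions: CBr4, PPh3, CH2Cl2, 0 °C
Reagents that add atoms: carbon tetrabromide, BrC(Br)(Br)Br
Why: Appel bromination, an SN2 displacement of the oxyphosphonium group at the primary carbon under neutral conditions that should not isomerise the alkene.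

Step 4
Reactants: 4 1-bromo-2-(Bic)ethane; 5 prop-2-yn-1-ol
Product: 9 (2Z)-3-iodo-2-[2-(Bic)ethyl]prop-2-en-1-ol, via alkylmagnesium bromide 6 (not isolated), via bromomagnesium propynolate 7 (not isolated), via cyclic vinylmagnesium alkoxide 8 (not isolated)
Conditions: (a) 4, Mg, THF, 40 °C; (b) 5, EtMgBr (1.0 equiv), THF, 0 °C; (c) a + b (6 in 1.3 equiv), CuI (10 mol%), THF–Et2O, 0 → 35 °C; (d) I2, −30 → 0 °C; aq. NH4Cl/Na2S2O3
Reagents that add atoms: iodine, II
Why: Copper-catalysed anti-carbomagnesiation of a propargylic magnesium alkoxide puts the alkyl group on the alkyne carbon next to CH2O and magnesium on the terminal carbon inside a five-membered C–Mg–O chelate, so iodinolysis with retention should place iodine cis to CH2OH and fix the alkene geometry of the target.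

Step 5
Reactants: 9 (2Z)-3-iodo-2-[2-(Bic)ethyl]prop-2-en-1-ol
Product: 10 tert-butyl{[(2Z)-3-iodo-2-[2-(Bic)ethyl]prop-2-en-1-yl]oxy}diphenylsilane
Conditions: t-BuPh2SiCl, imidazole, DMF, 0 °C → rt
Reagents that add atoms: tert-butyl(chloro)diphenylsilane, CC(C)(C)[Si](Cl)(c1ccccc1)c1ccccc1
Why: Silylation of the primary allylic alcohol; the tert-butyldiphenylsilyl ether should survive t-BuLi at −78 °C and the dilute acids of steps 10 and 11.

Step 6
Reactants: 10 tert-butyl{[(2Z)-3-iodo-2-[2-(Bic)ethyl]prop-2-en-1-yl]oxy}diphenylsilane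
Product: 12 (2Z)-3-{[tert-butyl(diphenyl)silyl]oxymethyl}-5-(Bic)pent-2-en-1-ol, via vinyllithium 11 (not isolated)
Conditions: t-BuLi (2.1 equiv), Et2O, −78 °C; (CH2O)n, −78 °C → rt; then H2O
Reagents that add atoms: formaldehyde (from paraformaldehyde), C=O
Why: Iodine–lithium exchange with retention of alkene geometry followed by 1,2-addition of the vinyllithium to formaldehyde; Et2O at −78 °C should suppress the 1,4 O-to-C silyl shift.

Step 7
Reactants: 12 (2Z)-3-{[tert-butyl(diphenyl)silyl]oxymethyl}-5-(Bic)pent-2-en-1-ol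
Product: 13 {[(2Z)-4-bromo-2-[2-(Bic)ethyl]but-2-en-1-yl]oxy}(tert-butyl)diphenylsilane
Conditions: CBr4, PPh3, CH2Cl2, −20 °C
Reagents that add atoms: carbon tetrabromide, BrC(Br)(Br)Br
Why: Appel bromination of the primary allylic alcohol by direct SN2 displacement, which should keep the position and geometry of the alkene.

Step 8
Reactants: 14 2,2-dimethyl-1,3-dioxan-5-one; 15 (R)-1-amino-2-(methoxymethyl)pyrrolidine (RAMP)
Product: 16 (2R)-N-(2,2-dimethyl-1,3-dioxan-5-ylidene)-2-(methoxymethyl)pyrrolidin-1-amine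
Conditions: benzene, reflux, Dean–Stark trap
Reagents that add atoms: none
Why: Hydrazone condensation driven by azeotropic removal of water; the ketone is symmetrical, so no regio- or stereochemical question arises.

Step 9
Reactants: 16 (2R)-N-(2,2-dimethyl-1,3-dioxan-5-ylidene)-2-(methoxymethyl)pyrrolidin-1-amine; 13 {[(2Z)-4-bromo-2-[2-(Bic)ethyl]but-2-en-1-yl]oxy}(tert-butyl)diphenylsilane
Product: 18 RAMP hydrazone of (4R)-4-[(2Z)-3-{[tert-butyl(diphenyl)silyl]oxymethyl}-5-(Bic)pent-2-en-1-yl]-2,2-dimethyl-1,3-dioxan-5-one, via lithium azaenolate 17 (not isolated)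
Conditions: 16 (1.3 equiv), t-BuLi (1.3 equiv), THF, −78 °C; then 13, −100 → −78 °C
Reagents that add atoms: none
Why: Enders RAMP-hydrazone α-alkylation: the lithium azaenolate, held rigid by chelation of lithium to the methoxymethyl oxygen, should be alkylated by the primary allylic bromide (SN2) on the face left open by the pyrrolidine, which for RAMP corresponds to (R) at the new dioxanone C4, the future furanone C5.

Step 10
Reactants: 18 RAMP hydrazone of the alkylated dioxanone
Product: 19 (4R)-4-[(2Z)-3-{[tert-butyl(diphenyl)silyl]oxymethyl}-5-(Bic)pent-2-en-1-yl]-2,2-dimethyl-1,3-dioxan-5-one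
Conditions: sat. aq. oxalic acid, Et2O, rt
Reagents that add atoms: water, O
Why: Mild two-phase acidic hydrolysis of the N,N-dialkylhydrazone, which should leave the acetonide, the silyl ether and the α-stereocentre untouched and returns the auxiliary in the aqueous phase.

Step 11
Reactants: 19 (4R)-4-[(2Z)-3-{[tert-butyl(diphenyl)silyl]oxymethyl}-5-(Bic)pent-2-en-1-yl]-2,2-dimethyl-1,3-dioxan-5-one
Product: 20 (3R,5Z)-6-{[tert-butyl(diphenyl)silyl]oxymethyl}-1,3-dihydroxy-8-(Bic)oct-5-en-2-one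
Conditions: 1 M aq. HCl, THF, 0 °C → rt
Reagents that add atoms: none
Why: Acid-catalysed acetal hydrolysis frees both hydroxyls; dilute acid at room temperature should spare the tert-butyldiphenylsilyl ether and the alkenes, and the absence of base avoids enolisation of the ketol centre.

Step 12
Reactants: 20 (3R,5Z)-6-{[tert-butyl(diphenyl)silyl]oxymethyl}-1,3-dihydroxy-8-(Bic)oct-5-en-2-one
Product: 21 (3R,5Z)-1-{[tert-butyl(dimethyl)silyl]oxy}-6-{[tert-butyl(diphenyl)silyl]oxymethyl}-3-hydroxy-8-(Bic)oct-5-en-2-one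
Conditions: t-BuMe2SiCl (1.05 equiv), imidazole, CH2Cl2, −20 → 0 °C
Reagents that add atoms: tert-butyl(chloro)dimethylsilane, CC(C)(C)[Si](C)(C)Cl
Why: Kinetically selective silylation of the primary hydroxyl over the more hindered secondary ketol hydroxyl with one equivalent of silyl chloride at low temperature.

Step 13
Reactants: 21 (3R,5Z)-1-{[tert-butyl(dimethyl)silyl]oxy}-6-{[tert-butyl(diphenyl)silyl]oxymethyl}-3-hydroxy-8-(Bic)oct-5-en-2-one; 22 (triphenylphosphoranylidene)ketene, Ph3P=C=C=O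
Product: 24 (5R)-4-{[tert-butyl(dimethyl)silyl]oxymethyl}-5-[(2Z)-3-{[tert-butyl(diphenyl)silyl]oxymethyl}-5-(Bic)pent-2-en-1-yl]furan-2(5H)-one, via acyl ylide 23 (not isolated)
Conditions: 22 (1.3 equiv), toluene, 60 → 110 °C
Reagents that add atoms: none
Why: The free ketol hydroxyl adds across the C=C of Ph3P=C=C=O to give the ester-stabilised acyl ylide 23, and its ylide carbon then attacks the adjacent ketone in an intramolecular Wittig reaction (oxaphosphetane, loss of Ph3PO), which forms the ring C3=C4 bond and with it the whole furanone. The closest known reaction type is the addition–Wittig domino of this cumulated ylide with α-hydroxy ketones and α-hydroxy esters, which gives butenolides and tetronates. The five-membered ring closes by 5-exo-trig attack of the ylide carbon (future C3) on the ketone carbon (future C4), and because the new alkene is endocyclic its geometry is not an issue. No stereocentre is created: C5 is brought in from step 9, and the base-free medium should keep this ketone α-centre from enolising until it has become the less acidic γ-centre of the butenolide. The step needs chemoselectivity for one hydroxyl and one carbonyl, secured because 21 has a single free OH and a single ketone, because the cumulated ylide itself does not olefinate carbonyl groups, and because neither ylide touches the isolated alkenes or the silyl ethers.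

Step 14
Reactants: 24 (5R)-4-{[tert-butyl(dimethyl)silyl]oxymethyl}-5-[(2Z)-3-{[tert-butyl(diphenyl)silyl]oxymethyl}-5-(Bic)pent-2-en-1-yl]furan-2(5H)-one
Product: 25 16-epi-luffarin L
Conditions: HF·pyridine, pyridine, THF, 0 °C → rt
Reagents that add atoms: none
Why: Fluoride-mediated cleavage of both silyl ethers under weakly acidic buffered conditions, which should neither open the butenolide nor epimerise its C5 centre.

**Compound list**

1 | (+)-sclareolide, (3aR,5aS,9aS,9bR)-3a,6,6,9a-tetramethyldecahydronaphtho[2,1-b]furan-2(1H)-one | C[C@]12CCCC([C@@H]1CC[C@@]3([C@@H]2CC(=O)O3)C)(C)C | starting material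
2 | methyl 2-(Bic)acetate | CC1=C(CC(=O)OC)[C@@]2(C)CCCC(C)(C)[C@@H]2CC1 | intermediate
3 | 2-(Bic)ethanol | CC1=C(CCO)[C@@]2(C)CCCC(C)(C)[C@@H]2CC1 | intermediate
4 | 1-bromo-2-(Bic)ethane | CC1=C(CCBr)[C@@]2(C)CCCC(C)(C)[C@@H]2CC1 | intermediate
5 | prop-2-yn-1-ol (propargyl alcohol) | C#CCO | starting material
6 | [2-(Bic)ethyl]magnesium bromide | CC1=C(CC[Mg]Br)[C@@]2(C)CCCC(C)(C)[C@@H]2CC1 | intermediate
7 | bromomagnesium prop-2-yn-1-olate | C#CCO[Mg]Br | intermediate
8 | 4-[2-(Bic)ethyl]-2,5-dihydro-1,2-oxamagnesole (cyclic vinylmagnesium alkoxide) | CC1=C(CCC2=C[Mg]OC2)[C@@]2(C)CCCC(C)(C)[C@@H]2CC1 | intermediate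
9 | (2Z)-3-iodo-2-[2-(Bic)ethyl]prop-2-en-1-ol | CC1=C(CC/C(=C/I)CO)[C@@]2(C)CCCC(C)(C)[C@@H]2CC1 | intermediate
10 | tert-butyl{[(2Z)-3-iodo-2-[2-(Bic)ethyl]prop-2-en-1-yl]oxy}diphenylsilane | CC1=C(CC/C(=C/I)CO[Si](c2ccccc2)(c2ccccc2)C(C)(C)C)[C@@]2(C)CCCC(C)(C)[C@@H]2CC1 | intermediate
11 | [(1Z)-3-{[tert-butyl(diphenyl)silyl]oxy}-2-[2-(Bic)ethyl]prop-1-en-1-yl]lithium | CC1=C(CC/C(=C/[Li])CO[Si](c2ccccc2)(c2ccccc2)C(C)(C)C)[C@@]2(C)CCCC(C)(C)[C@@H]2CC1 | intermediate
12 | (2Z)-3-{[tert-butyl(diphenyl)silyl]oxymethyl}-5-(Bic)pent-2-en-1-ol | CC1=C(CC/C(=C/CO)CO[Si](c2ccccc2)(c2ccccc2)C(C)(C)C)[C@@]2(C)CCCC(C)(C)[C@@H]2CC1 | intermediate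
13 | {[(2Z)-4-bromo-2-[2-(Bic)ethyl]but-2-en-1-yl]oxy}(tert-butyl)diphenylsilane | CC1=C(CC/C(=C/CBr)CO[Si](c2ccccc2)(c2ccccc2)C(C)(C)C)[C@@]2(C)CCCC(C)(C)[C@@H]2CC1 | intermediate
14 | 2,2-dimethyl-1,3-dioxan-5-one | CC1(C)OCC(=O)CO1 | starting material
15 | (R)-1-amino-2-(methoxymethyl)pyrrolidine (RAMP) | COC[C@H]1CCCN1N | starting material
16 | (2R)-N-(2,2-dimethyl-1,3-dioxan-5-ylidene)-2-(methoxymethyl)pyrrolidin-1-amine | COC[C@H]1CCCN1N=C1COC(C)(C)OC1 | intermediate
17 | lithium azaenolate of 16, lithium (2,2-dimethyl-4H-1,3-dioxin-5-yl)[(2R)-2-(methoxymethyl)pyrrolidin-1-yl]amide | COC[C@H]1CCCN1N([Li])C1=COC(C)(C)OC1 | intermediate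
18 | (2R)-N-{(4R)-4-[(2Z)-3-{[tert-butyl(diphenyl)silyl]oxymethyl}-5-(Bic)pent-2-en-1-yl]-2,2-dimethyl-1,3-dioxan-5-ylidene}-2-(methoxymethyl)pyrrolidin-1-amine | CC1=C(CC/C(=C/C[C@H]2OC(C)(C)OCC2=NN2CCC[C@@H]2COC)CO[Si](c2ccccc2)(c2ccccc2)C(C)(C)C)[C@@]2(C)CCCC(C)(C)[C@@H]2CC1 | intermediate
19 | (4R)-4-[(2Z)-3-{[tert-butyl(diphenyl)silyl]oxymethyl}-5-(Bic)pent-2-en-1-yl]-2,2-dimethyl-1,3-dioxan-5-one | CC1=C(CC/C(=C/C[C@H]2OC(C)(C)OCC2=O)CO[Si](c2ccccc2)(c2ccccc2)C(C)(C)C)[C@@]2(C)CCCC(C)(C)[C@@H]2CC1 | intermediate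
20 | (3R,5Z)-6-{[tert-butyl(diphenyl)silyl]oxymethyl}-1,3-dihydroxy-8-(Bic)oct-5-en-2-one | CC1=C(CC/C(=C/C[C@@H](O)C(=O)CO)CO[Si](c2ccccc2)(c2ccccc2)C(C)(C)C)[C@@]2(C)CCCC(C)(C)[C@@H]2CC1 | intermediate
21 | (3R,5Z)-1-{[tert-butyl(dimethyl)silyl]oxy}-6-{[tert-butyl(diphenyl)silyl]oxymethyl}-3-hydroxy-8-(Bic)oct-5-en-2-one | CC1=C(CC/C(=C/C[C@@H](O)C(=O)CO[Si](C)(C)C(C)(C)C)CO[Si](c2ccccc2)(c2ccccc2)C(C)(C)C)[C@@]2(C)CCCC(C)(C)[C@@H]2CC1 | intermediate
22 | (triphenylphosphoranylidene)ketene | O=C=C=P(c1ccccc1)(c1ccccc1)c1ccccc1 | starting material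
23 | (3R,5Z)-1-{[tert-butyl(dimethyl)silyl]oxy}-6-{[tert-butyl(diphenyl)silyl]oxymethyl}-2-oxo-8-(Bic)oct-5-en-3-yl (triphenylphosphoranylidene)acetate | CC1=C(CC/C(=C/C[C@@H](OC(=O)C=P(c2ccccc2)(c2ccccc2)c2ccccc2)C(=O)CO[Si](C)(C)C(C)(C)C)CO[Si](c2ccccc2)(c2ccccc2)C(C)(C)C)[C@@]2(C)CCCC(C)(C)[C@@H]2CC1 | intermediate
24 | (5R)-4-{[tert-butyl(dimethyl)silyl]oxymethyl}-5-[(2Z)-3-{[tert-butyl(diphenyl)silyl]oxymethyl}-5-(Bic)pent-2-en-1-yl]furan-2(5H)-one | CC1=C(CC/C(=C/C[C@H]2OC(=O)C=C2CO[Si](C)(C)C(C)(C)C)CO[Si](c2ccccc2)(c2ccccc2)C(C)(C)C)[C@@]2(C)CCCC(C)(C)[C@@H]2CC1 | intermediate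
25 | 16-epi-luffarin L, (5R)-4-(hydroxymethyl)-5-[(2Z)-3-(hydroxymethyl)-5-(Bic)pent-2-en-1-yl]furan-2(5H)-one | CC1=C(CC/C(=C/C[C@H]2OC(=O)C=C2CO)CO)[C@@]2(C)CCCC(C)(C)[C@@H]2CC1 | target

**Step count**

Total step count: 14. Longest linear sequence: 13 steps (steps 1–7 and 9–14, from sclareolide); step 8 is a one-step side branch.

**Steps most likely to fail**

Step 4. The alkylmagnesium reagent may deprotonate the acetylenic C–H instead of adding, and the vinylmagnesium chelate may be protonated before iodinolysis, so that conversion of the bromide stalls. The fallback sets out from 4 and builds the alkene by carbonyl olefination instead: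
- Alkylation of methyl bis(2,2,2-trifluoroethyl)phosphonoacetate with 4 (NaH, DMF) should give the α-alkylated phosphonate F1.
- Still–Gennari olefination of F1 (KN(SiMe3)2, 18-crown-6, THF, −78 °C) with (tert-butyldimethylsilyloxy)acetaldehyde should give the (Z)-enoate F2, with the ester cis to the silyloxymethyl group.
- i-Bu2AlH (CH2Cl2, −78 °C) should reduce the ester to the allylic alcohol F3.
- t-BuPh2SiCl/imidazole should give the bis-silyl ether F4.
- PPTS in MeOH should remove the primary tert-butyldimethylsilyl ether selectively, and the route is rejoined at 12.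

Step 13. Addition of the hindered ketol hydroxyl to the cumulated ylide may be slow at the temperature the Wittig closure needs, so that thermal epimerisation of the ketone α-centre or silyl migration between the two oxygens flanking the ketone competes. The fallback sets out from 21 and separates acylation from ring closure. Esterification with diethylphosphonoacetic acid (DCC, DMAP cat., CH2Cl2, 0 °C) should give the phosphonoacetate ester F5. An intramolecular Horner–Wadsworth–Emmons reaction under Masamune–Roush conditions (LiCl, i-Pr2NEt, MeCN, rt) should then close the same C3=C4 bond, and the route is rejoined at 24.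

Step 6. The (Z)-γ-silyloxy vinyllithium may undergo 1,4 O-to-C silyl migration or be protonated before the slowly depolymerising paraformaldehyde captures it. The fallback sets out from 10 and avoids the organolithium. Methoxycarbonylation (Pd(PPh3)2Cl2 cat., CO 1 atm, MeOH, Et3N, DMF, 60 °C) should give the (Z)-enoate F6 with retention of geometry. Reduction with i-Bu2AlH (CH2Cl2, −78 °C) then rejoins the route at 12.

**Further compounds**

F1 | step 4 | methyl 2-[bis(2,2,2-trifluoroethoxy)phosphoryl]-4-(Bic)butanoate (both epimers at C2) | CC1=C(CCC(C(=O)OC)P(=O)(OCC(F)(F)F)OCC(F)(F)F)[C@@]2(C)CCCC(C)(C)[C@@H]2CC1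
F2 | step 4 | methyl (2Z)-4-{[tert-butyl(dimethyl)silyl]oxy}-2-[2-(Bic)ethyl]but-2-enoate | CC1=C(CC/C(=C/CO[Si](C)(C)C(C)(C)C)C(=O)OC)[C@@]2(C)CCCC(C)(C)[C@@H]2CC1
F3 | step 4 | (2Z)-4-{[tert-butyl(dimethyl)silyl]oxy}-2-[2-(Bic)ethyl]but-2-en-1-ol | CC1=C(CC/C(=C/CO[Si](C)(C)C(C)(C)C)CO)[C@@]2(C)CCCC(C)(C)[C@@H]2CC1
F4 | step 4 | (2Z)-4-{[tert-butyl(dimethyl)silyl]oxy}-1-{[tert-butyl(diphenyl)silyl]oxy}-2-[2-(Bic)ethyl]but-2-ene | CC1=C(CC/C(=C/CO[Si](C)(C)C(C)(C)C)CO[Si](c2ccccc2)(c2ccccc2)C(C)(C)C)[C@@]2(C)CCCC(C)(C)[C@@H]2CC1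
F5 | step 13 | (3R,5Z)-1-{[tert-butyl(dimethyl)silyl]oxy}-6-{[tert-butyl(diphenyl)silyl]oxymethyl}-2-oxo-8-(Bic)oct-5-en-3-yl (diethoxyphosphoryl)acetate | CC1=C(CC/C(=C/C[C@@H](OC(=O)CP(=O)(OCC)OCC)C(=O)CO[Si](C)(C)C(C)(C)C)CO[Si](c2ccccc2)(c2ccccc2)C(C)(C)C)[C@@]2(C)CCCC(C)(C)[C@@H]2CC1
F6 | step 6 | methyl (2Z)-3-{[tert-butyl(diphenyl)silyl]oxymethyl}-5-(Bic)pent-2-enoate | CC1=C(CC/C(=C/C(=O)OC)CO[Si](c2ccccc2)(c2ccccc2)C(C)(C)C)[C@@]2(C)CCCC(C)(C)[C@@H]2CC1
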